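**Retrosynthetic overview**
- Rings A, B and C of the flavanone and its C2 stereocentre are bought intact from the chiral pool; no flavanone ring is built.
- The bond between chromanone C6 and side-chain C8 is cut back to a trans-glycidate ester tethered through the chromanone 5-oxygen. A new epoxy–arene cyclisation closes a six-membered aryl lactone (first ring formed), which sets C8, keeps C7 and forces reaction at chromanone C6 instead of chromanone C8.
- The tether lactone is opened again (thioester, then aldehyde at C6).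
- The C5–C6 bond and both carbinol centres come from one chelation-controlled γ-silyloxyallylstannane addition.
- The 5,6-dihydro-2H-pyran-2-one is the last ring formed (acrylate ring-closing metathesis), followed by one acid deprotection.

Assumption: the trans-glycidic ester 1, methyl (2R,3S)-3-phenyloxirane-2-carboxylate, is bought as the single enantiomer.

Locants: unprefixed locants C2 to C8 are those of the lactone ring and side chain of the target (C2 lactone carbonyl, C5 and C7 carbinols, C6 ring CH–O, C8 diarylmethine). Positions of the flavanone core are always written with the word "chromanone" (chromanone C2, C4, C5, C6, C7, C8).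

**Step 1**
Reactants: 1 methyl (2R,3S)-3-phenyloxirane-2-carboxylate
Product: 2 potassium (2R,3S)-3-phenyloxirane-2-carboxylate
Conditions: KOH (1.0 equiv), EtOH, 0 °C, salt filtered off
Reagents that add atoms: potassium hydroxide, [K+].[OH-]
Why: Ester saponification with one equivalent of hydroxide at 0 °C precipitates the glycidate salt and leaves the oxirane and both stereocentres untouched.

**Step 2**
Reactants: 3 (S)-pinocembrin, (2S)-5,7-dihydroxy-2-phenylchroman-4-one
Product: 4 (2S)-5-hydroxy-7-(methoxymethoxy)-2-phenylchroman-4-one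
Conditions: MOMCl (1.1 equiv), i-Pr2NEt (1.5 equiv), CH2Cl2, 0 °C to rt
Reagents that add atoms: chloromethyl methyl ether, COCCl
Why: Selective O-alkylation (MOM ether formation) of the free, acidic 7-OH, because the 5-OH is locked in a hydrogen bond to the chromanone C4 ketone; the mild amine base does not open the flavanone, so chromanone C2 stays (S).

**Step 3**
Reactants: 4 (2S)-5-hydroxy-7-(methoxymethoxy)-2-phenylchroman-4-one; 2 potassium (2R,3S)-3-phenyloxirane-2-carboxylate
Product: 5 (2S)-7-(methoxymethoxy)-4-oxo-2-phenylchroman-5-yl (2R,3S)-3-phenyloxirane-2-carboxylate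
Conditions: EDC·HCl (1.5 equiv), DMAP (0.3 equiv), CH2Cl2, 0 °C to rt
Reagents that add atoms: none
Why: Steglich esterification (carbodiimide activation, DMAP acyl transfer) acylates the only free hydroxyl, the 5-OH, without opening the oxirane; no stereocentre is involved.

**Step 4**
Reactants: 5 (2S)-7-(methoxymethoxy)-4-oxo-2-phenylchroman-5-yl (2R,3S)-3-phenyloxirane-2-carboxylate
Product: 6 (3R,4S,8S)-3-hydroxy-5-(methoxymethoxy)-4,8-diphenyl-3,4,8,9-tetrahydro-2H,10H-pyrano[2,3-f]chromene-2,10-dione (tether lactone; target locants 7R, 8S, chromanone 2S; 7-OH and 8-Ph trans)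
Conditions: Sc(OTf)3 (5 mol %), 2,6-di-tert-butylpyridine (10 mol %), 1,1,1,3,3,3-hexafluoropropan-2-ol–CH2Cl2 1:3, 0.005 M, 0 °C to rt
Reagents that add atoms: none
Why: Proposed new method: a Lewis-acid-catalysed intramolecular epoxy–arene (Friedel–Crafts) cyclisation in which the aryl ester itself is the tether; Sc(OTf)3 chelates the ester carbonyl and the oxirane oxygen and, helped by the ionising solvent, loosens the benzylic C8–O bond; the only ring carbon that can reach C8 through a six-membered transition state is chromanone C6 (ortho to the tethering 5-oxygen, also ortho to the 7-OMOM donor and para to the ring oxygen), so chromanone C8 cannot compete; backside attack inverts C8 and leaves C7 untouched, giving the trans 3-hydroxy-4-phenyl lactone (7R,8S); attack goes to the benzylic and not the α-carbonyl oxirane carbon because phenyl stabilises the developing cation; the closest known reaction types are the epoxy–arene cyclisation of aryl glycidyl ethers and N-aryl glycidamides to trans-4-aryl-3-hydroxy chromans and quinolinones and the acid-mediated cyclisation of aryl cinnamates to 4-aryl-3,4-dihydrocoumarins, neither shown for an aryl glycidate ester.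

**Step 5**
Reactants: 6 tether lactone (free 7-OH)
Product: 7 (3R,4S,8S)-3,5-bis(methoxymethoxy)-4,8-diphenyl-3,4,8,9-tetrahydro-2H,10H-pyrano[2,3-f]chromene-2,10-dione
Conditions: MOMCl (3 equiv), i-Pr2NEt (4 equiv), Bu4NI (10 mol %), CH2Cl2, 0 to 35 °C
Reagents that add atoms: chloromethyl methyl ether, COCCl
Why: MOM ether formation at the only free hydroxyl (iodide-catalysed O-alkylation) installs the chelating α-alkoxy group needed for step 9; the hindered amine does not epimerise C7.

**Step 6**
Reactants: 7 bis-MOM tether lactone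
Product: 8 S-ethyl (2R,3S)-3-[(2S)-5-hydroxy-7-(methoxymethoxy)-4-oxo-2-phenylchroman-6-yl]-2-(methoxymethoxy)-3-phenylpropanethioate
Conditions: AlMe3 (1.6 equiv), EtSH (1.8 equiv), CH2Cl2, 0 °C; aq. potassium sodium tartrate work-up
Reagents that add atoms: ethanethiol, CCS
Why: Aluminium thiolate ester-to-thioester exchange (Me2AlSEt) opens the activated aryl lactone irreversibly because a strong Al–O(aryl) bond forms; the freed chromanone 5-OH then hydrogen-bonds to the chromanone C4 ketone and shields it.

**Step 7**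
Reactants: 8 S-ethyl thioester
Product: 9 (2R,3S)-3-[(2S)-5-hydroxy-7-(methoxymethoxy)-4-oxo-2-phenylchroman-6-yl]-2-(methoxymethoxy)-3-phenylpropanal
Conditions: Et3SiH (3 equiv), Pd/C (10 mol % Pd), acetone, rt
Reagents that add atoms: none
Why: Fukuyama reduction (palladium-catalysed hydrosilane reduction of a thioester) stops at the aldehyde and leaves the aryl ketone, the MOM acetals and C7 untouched; 9 may rest as its lactol with the chromanone 5-OH, which reacts as the aldehyde.

**Step 8**
Reactants: 10 (allyloxy)(tert-butyl)dimethylsilane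
Product: 12 (Z)-tributyl[3-(tert-butyldimethylsilyloxy)prop-2-en-1-yl]stannane, via (Z)-3-(tert-butyldimethylsilyloxy)allyllithium 11 (not isolated)
Conditions: s-BuLi (1.1 equiv), THF–HMPA, −78 °C; then Bu3SnCl (1.1 equiv), −78 to 0 °C
Reagents that add atoms: sec-butyllithium, CCC(C)[Li] (its lithium stays in 11 only); tributyltin chloride, CCCC[Sn](Cl)(CCCC)CCCC
Why: Allylic lithiation of the silyl allyl ether gives the oxygen-chelated (Z)-allyllithium, and stannylation at the carbon remote from oxygen gives the (Z)-γ-silyloxyallylstannane.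

**Step 9**
Reactants: 9 α-MOM-oxy aldehyde; 12 (Z)-γ-silyloxyallylstannane
Product: 13 (2S)-6-[(1S,2R,3S,4S)-4-(tert-butyldimethylsilyloxy)-3-hydroxy-2-(methoxymethoxy)-1-phenylhex-5-en-1-yl]-5-hydroxy-7-(methoxymethoxy)-2-phenylchroman-4-one (target locants 5S,6S,7R,8S; the C6 label differs from the target only because of the silyl group)
Conditions: MgBr2·OEt2 (3 equiv), 12 (2 equiv), CH2Cl2, −25 to 0 °C
Reagents that add atoms: none
Why: Chelation-controlled Keck-type γ-alkoxyallylstannane addition: MgBr2 bridges the aldehyde oxygen and the C7 OMOM group, attack on the chelate face opposite the C8 substituent sets C6 (6,7-syn) and the (Z)-stannane sets C5 (5,6-syn); the aryl ketone does not react with allylstannanes.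

**Step 10**
Reactants: 13 homoallylic alcohol
Product: 14 (3S,4S,5R,6S)-3-(tert-butyldimethylsilyloxy)-6-[(2S)-5-hydroxy-7-(methoxymethoxy)-4-oxo-2-phenylchroman-6-yl]-5-(methoxymethoxy)-6-phenylhex-1-en-4-yl prop-2-enoate
Conditions: acryloyl chloride (1.5 equiv), i-Pr2NEt (3 equiv), CH2Cl2, −40 to 0 °C
Reagents that add atoms: acryloyl chloride, C=CC(=O)Cl
Why: O-acylation of the secondary C6-OH; the chromanone 5-OH is hydrogen-bonded to the ketone and flanked by two ortho substituents, so it stays free at low temperature without DMAP.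

**Step 11**
Reactants: 14 acrylate
Product: 15 (5S,6S)-5-(tert-butyldimethylsilyloxy)-6-{(1R,2S)-2-[(2S)-5-hydroxy-7-(methoxymethoxy)-4-oxo-2-phenylchroman-6-yl]-1-(methoxymethoxy)-2-phenylethyl}-5,6-dihydro-2H-pyran-2-one
Conditions: second-generation Grubbs catalyst RuCl2(=CHPh)(PCy3)(H2IMes) (8 mol %), CH2Cl2 (2 mM), 40 °C
Reagents that add atoms: none
Why: Ring-closing metathesis of the acrylate with the allylic vinyl group closes the six-membered (Z)-enoate lactone and releases ethene; no stereocentre is touched.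

**Step 12**
Reactants: 15 protected lactone
Product: 16 target, (5S,6R)-5-hydroxy-6-{(1R,2S)-2-[(2S)-5,7-dihydroxy-4-oxo-2-phenylchroman-6-yl]-1-hydroxy-2-phenylethyl}-5,6-dihydro-2H-pyran-2-one (CNP0136207.1)
Conditions: HCl (3 M) in MeOH–THF 1:1, 0 °C to rt
Reagents that add atoms: none
Why: Acid-catalysed acetal exchange removes both MOM groups and acidic methanolysis removes the TBS ether; flavanone, enoate lactone and all five stereocentres are stable to dilute methanolic HCl at room temperature.

**Compound list**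
1 | methyl (2R,3S)-3-phenyloxirane-2-carboxylate | COC(=O)[C@@H]1O[C@H]1c1ccccc1 | starting material
2 | potassium (2R,3S)-3-phenyloxirane-2-carboxylate | [K+].[O-]C(=O)[C@@H]1O[C@H]1c1ccccc1 | intermediate
3 | (S)-pinocembrin, (2S)-5,7-dihydroxy-2-phenylchroman-4-one | O=C1C[C@@H](c2ccccc2)Oc2cc(O)cc(O)c12 | starting material
4 | (2S)-5-hydroxy-7-(methoxymethoxy)-2-phenylchroman-4-one | O=C1C[C@@H](c2ccccc2)Oc2cc(OCOC)cc(O)c12 | intermediate
5 | (2S)-7-(methoxymethoxy)-4-oxo-2-phenylchroman-5-yl (2R,3S)-3-phenyloxirane-2-carboxylate | O=C1C[C@@H](c2ccccc2)Oc2cc(OCOC)cc(OC(=O)[C@@H]3O[C@H]3c3ccccc3)c12 | intermediate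
6 | (3R,4S,8S)-3-hydroxy-5-(methoxymethoxy)-4,8-diphenyl-3,4,8,9-tetrahydro-2H,10H-pyrano[2,3-f]chromene-2,10-dione | O=C1[C@H](O)[C@@H](c2ccccc2)c2c(OCOC)cc3c(c2O1)C(=O)C[C@@H](c2ccccc2)O3 | intermediate
7 | (3R,4S,8S)-3,5-bis(methoxymethoxy)-4,8-diphenyl-3,4,8,9-tetrahydro-2H,10H-pyrano[2,3-f]chromene-2,10-dione | O=C1[C@H](OCOC)[C@@H](c2ccccc2)c2c(OCOC)cc3c(c2O1)C(=O)C[C@@H](c2ccccc2)O3 | intermediate
8 | S-ethyl (2R,3S)-3-[(2S)-5-hydroxy-7-(methoxymethoxy)-4-oxo-2-phenylchroman-6-yl]-2-(methoxymethoxy)-3-phenylpropanethioate | CCSC(=O)[C@H](OCOC)[C@@H](c2ccccc2)c2c(OCOC)cc3c(c2O)C(=O)C[C@@H](c2ccccc2)O3 | intermediate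
9 | (2R,3S)-3-[(2S)-5-hydroxy-7-(methoxymethoxy)-4-oxo-2-phenylchroman-6-yl]-2-(methoxymethoxy)-3-phenylpropanal | O=C[C@H](OCOC)[C@@H](c2ccccc2)c2c(OCOC)cc3c(c2O)C(=O)C[C@@H](c2ccccc2)O3 | intermediate
10 | (allyloxy)(tert-butyl)dimethylsilane | C=CCO[Si](C)(C)C(C)(C)C | starting material
11 | (Z)-3-(tert-butyldimethylsilyloxy)allyllithium | [Li]C/C=C\O[Si](C)(C)C(C)(C)C | intermediate (not isolated)
12 | (Z)-tributyl[3-(tert-butyldimethylsilyloxy)prop-2-en-1-yl]stannane | CCCC[Sn](CCCC)(CCCC)C/C=C\O[Si](C)(C)C(C)(C)C | intermediate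
13 | (2S)-6-[(1S,2R,3S,4S)-4-(tert-butyldimethylsilyloxy)-3-hydroxy-2-(methoxymethoxy)-1-phenylhex-5-en-1-yl]-5-hydroxy-7-(methoxymethoxy)-2-phenylchroman-4-one | C=C[C@H](O[Si](C)(C)C(C)(C)C)[C@H]([C@H](OCOC)[C@@H](c2ccccc2)c2c(OCOC)cc3c(c2O)C(=O)C[C@@H](c2ccccc2)O3)O | intermediate
14 | (3S,4S,5R,6S)-3-(tert-butyldimethylsilyloxy)-6-[(2S)-5-hydroxy-7-(methoxymethoxy)-4-oxo-2-phenylchroman-6-yl]-5-(methoxymethoxy)-6-phenylhex-1-en-4-yl prop-2-enoate | C=C[C@H](O[Si](C)(C)C(C)(C)C)[C@H]([C@H](OCOC)[C@@H](c2ccccc2)c2c(OCOC)cc3c(c2O)C(=O)C[C@@H](c2ccccc2)O3)OC(=O)C=C | intermediate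
15 | (5S,6S)-5-(tert-butyldimethylsilyloxy)-6-{(1R,2S)-2-[(2S)-5-hydroxy-7-(methoxymethoxy)-4-oxo-2-phenylchroman-6-yl]-1-(methoxymethoxy)-2-phenylethyl}-5,6-dihydro-2H-pyran-2-one | O=C1C=C[C@H](O[Si](C)(C)C(C)(C)C)[C@H]([C@H](OCOC)[C@@H](c2ccccc2)c2c(OCOC)cc3c(c2O)C(=O)C[C@@H](c2ccccc2)O3)O1 | intermediate
16 | (5S,6R)-5-hydroxy-6-{(1R,2S)-2-[(2S)-5,7-dihydroxy-4-oxo-2-phenylchroman-6-yl]-1-hydroxy-2-phenylethyl}-5,6-dihydro-2H-pyran-2-one | O=C1C=C[C@H](O)[C@H]([C@H](O)[C@@H](c2ccccc2)c2c(O)cc3c(c2O)C(=O)C[C@@H](c2ccccc2)O3)O1 | target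

**Step count and risks**

Total step count: 12. Longest linear sequence: 10 steps (3 to 16 through steps 2, 3, 4, 5, 6, 7, 9, 10, 11, 12).

The three steps most likely to fail:

Step 4 (the proposed new cyclisation). The ester-deactivated oxirane may rearrange (hydride or acyl shift), the benzylic centre may ionise fully and lose stereochemical integrity, or the aryl MOM ether may be lost before the moderately nucleophilic ring A attacks. The fallback uses known chemistry, sets out from 4 (together with 1) and comes back at 6. It is the untethered Lewis-acid Friedel–Crafts opening of glycidic ester 1 by flavanone 4 (boron trifluoride diethyl etherate, CH2Cl2, −78 to −20 °C), which arylates the benzylic oxirane carbon with inversion but at both free positions of ring A. It gives the chromanone C6 adduct methyl (2R,3S)-2-hydroxy-3-[(2S)-5-hydroxy-7-(methoxymethoxy)-4-oxo-2-phenylchroman-6-yl]-3-phenylpropanoate F1 together with its chromanone C8 regioisomer methyl (2R,3S)-2-hydroxy-3-[(2S)-5-hydroxy-7-(methoxymethoxy)-4-oxo-2-phenylchroman-8-yl]-3-phenylpropanoate F2. Only the C6 adduct has a phenol ortho to the new side chain. It lactonises (pyridinium p-toluenesulfonate cat., toluene, 80 °C) to 6, which is then separated by chromatography from the C8 adduct, which cannot lactonise. Regiocontrol is lost and about half the material with it, but the route continues unchanged from 6.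

Step 6 (thiolytic lactone opening). Me2AlSEt may also attack the MOM acetals or the aryl ketone, or thioester 8 may re-close to 7 on handling. The fallback sets out from 7 and comes back at 9, bypassing 8 and step 7. Lactone 7 is opened with Me2AlN(OMe)Me (from AlMe3 and MeNHOMe·HCl, CH2Cl2, 0 °C) to the amide (2R,3S)-3-[(2S)-5-hydroxy-7-(methoxymethoxy)-4-oxo-2-phenylchroman-6-yl]-N-methoxy-2-(methoxymethoxy)-N-methyl-3-phenylpropanamide F3. This is reduced with (i-Bu)2AlH (2.2 equiv, THF, −78 °C): the first equivalent ties the chromanone 5-phenoxide and the chromanone C4 ketone into an aluminium chelate, the second reduces the amide to aldehyde 9.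

Step 12 (acid deprotection on the finished lactone). The secondary MOM ether at C7 needs prolonged acid, during which the 5-hydroxy enoate lactone can undergo methanolysis, translactonisation to a butenolide or oxa-Michael addition. The fallback sets out from 14 and comes back at 16, reversing the order of the last two operations. The three protecting groups are hydrolysed on the open-chain acrylate 14 (6 M aq. HCl–THF 1:4, rt) to give (3S,4R,5R,6S)-6-[(2S)-5,7-dihydroxy-4-oxo-2-phenylchroman-6-yl]-3,5-dihydroxy-6-phenylhex-1-en-4-yl prop-2-enoate F4. The ring is then closed last by metathesis with the same ruthenium catalyst (CH2Cl2, 40 °C), which tolerates free hydroxyls, to give 16 directly, so the lactone never meets acid.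

**Further compounds**
F1 | step 4 | methyl (2R,3S)-2-hydroxy-3-[(2S)-5-hydroxy-7-(methoxymethoxy)-4-oxo-2-phenylchroman-6-yl]-3-phenylpropanoate | COC(=O)[C@H](O)[C@@H](c2ccccc2)c2c(OCOC)cc3c(c2O)C(=O)C[C@@H](c2ccccc2)O3
F2 | step 4 | methyl (2R,3S)-2-hydroxy-3-[(2S)-5-hydroxy-7-(methoxymethoxy)-4-oxo-2-phenylchroman-8-yl]-3-phenylpropanoate | COC(=O)[C@H](O)[C@@H](c1ccccc1)c1c(OCOC)cc(O)c2C(=O)C[C@@H](c3ccccc3)Oc12
F3 | step 6 | (2R,3S)-3-[(2S)-5-hydroxy-7-(methoxymethoxy)-4-oxo-2-phenylchroman-6-yl]-N-methoxy-2-(methoxymethoxy)-N-methyl-3-phenylpropanamide | CON(C)C(=O)[C@H](OCOC)[C@@H](c2ccccc2)c2c(OCOC)cc3c(c2O)C(=O)C[C@@H](c2ccccc2)O3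
F4 | step 12 | (3S,4R,5R,6S)-6-[(2S)-5,7-dihydroxy-4-oxo-2-phenylchroman-6-yl]-3,5-dihydroxy-6-phenylhex-1-en-4-yl prop-2-enoate | C=C[C@H](O)[C@H]([C@H](O)[C@@H](c2ccccc2)c2c(O)cc3c(c2O)C(=O)C[C@@H](c2ccccc2)O3)OC(=O)C=C
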